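**Plan** (labdane numbering: ring A = C1–C5, C10; ring B = C5–C10; C17 = exocyclic CH2 on C8; side chain C11–C15 on C9; C4 carries CH3 and CH2O-tigloyl)

- Retrosynthetic cuts, in order: the C15 O–Si bond; the C12–C13 bond (alkyl–alkenyl coupling); the C3 O-acetyl bond; then C10–C9 and C4–C5 together (rings B and A, with the C8=C17 alkene); then the C3–C4 epoxide and the C–O bond of a terminal E-CH2OH.
- Enabling feature: the C3 oxygen sits next to quaternary C4, and C4, C5=C10 and C9=C8 stand in 1,5-relationships (head-to-tail isoprenoid rings A and B) with a methylene on C8. This is the retron of an epoxide-triggered radical bicyclization that ends by hydrogen loss from the C8 methyl.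
- Forward: C16 homofarnesyl bromide → terminal allylic oxidation → asymmetric epoxidation → tiglate → one operation closes ring A, then ring B (the last ring) → acetate → side chain joined at C12 → desilylation.
- Stereochemistry: C3 comes from the Sharpless epoxidation (D-(−)-tartrate); C4, C5, C10 and C9 are relayed from C3 in the chair–chair cascade, the two E alkenes of the chain fixing the trans fusion and the equatorial C9 substituent. The 13E alkene comes from a syn hydrozirconation, the tiglate geometry from tiglic acid.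
- The precursor ends at C12 in a bromide, so no third ring can form; the same bromide is then the coupling handle, and the tiglate the target needs serves as the protecting group of the C4 CH2O.

Key step: step 5

Assumption: (3E,7E)-homofarnesol 1 is taken as a commercial fragrance intermediate in geometrically pure form.

**Step 1**
Reactants: 1 (3E,7E)-4,8,12-trimethyltrideca-3,7,11-trien-1-ol
Product: 2 (6E,10E)-13-bromo-2,6,10-trimethyltrideca-2,6,10-triene
Conditions: CBr4, PPh3, CH2Cl2, 0 °C
Reagents that add atoms: carbon tetrabromide, BrC(Br)(Br)Br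
Why: Appel bromination of the primary alcohol (SN2 on the alkoxyphosphonium ion) runs under neutral conditions that should leave the three trisubstituted alkenes and their geometry untouched.

**Step 2**
Reactants: 2 (6E,10E)-13-bromo-2,6,10-trimethyltrideca-2,6,10-triene
Product: 3 (2E,6E,10E)-13-bromo-2,6,10-trimethyltrideca-2,6,10-trien-1-ol
Conditions: SeO2 (cat.), salicylic acid (cat.), t-BuOOH, CH2Cl2, 0 °C → rt, stopped at partial conversion, 2 recycled
Reagents that add atoms: tert-butyl hydroperoxide, CC(C)(C)OO (terminal oxidant; the oxygen is passed on by catalytic selenium dioxide, O=[Se]=O)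
Why: Riley-type allylic hydroxylation (ene reaction, then [2,3]-shift) should attack the electron-rich terminal isopropylidene group and, by its E rule, oxidize the methyl trans to the chain, giving the E allylic alcohol whose CH2OH becomes the equatorial C4 substituent.

**Step 3**
Reactants: 3 (2E,6E,10E)-13-bromo-2,6,10-trimethyltrideca-2,6,10-trien-1-ol
Product: 4 [(2R,3R)-3-[(3E,7E)-10-bromo-3,7-dimethyldeca-3,7-dien-1-yl]-2-methyloxiran-2-yl]methanol
Conditions: Ti(Oi-Pr)4 (cat.), D-(−)-diethyl tartrate (cat.), t-BuOOH, 4 Å MS, CH2Cl2, −20 °C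
Reagents that add atoms: tert-butyl hydroperoxide, CC(C)(C)OO
Why: Sharpless asymmetric epoxidation touches only the allylic-alcohol alkene; D-(−)-tartrate should deliver oxygen to the face that gives the (2R,3R)-epoxide, so the future C3 (R) is set by the reagent and the C3/C4 relationship by the E alkene.

**Step 4**
Reactants: 4 [(2R,3R)-3-[(3E,7E)-10-bromo-3,7-dimethyldeca-3,7-dien-1-yl]-2-methyloxiran-2-yl]methanol; 5 tiglic acid, (2E)-2-methylbut-2-enoic acid
Product: 6 [(2R,3R)-3-[(3E,7E)-10-bromo-3,7-dimethyldeca-3,7-dien-1-yl]-2-methyloxiran-2-yl]methyl (2E)-2-methylbut-2-enoate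
Conditions: DCC, DMAP (cat.), CH2Cl2, 0 °C → rt
Reagents that add atoms: none
Why: Steglich esterification acylates the primary alcohol under neutral conditions, without opening the epoxide or isomerizing the tiglate, and installs the ester of the target so that no separate protecting group is needed.

**Step 5**
Reactants: 6 [(2R,3R)-3-[(3E,7E)-10-bromo-3,7-dimethyldeca-3,7-dien-1-yl]-2-methyloxiran-2-yl]methyl (2E)-2-methylbut-2-enoate
Product: 8 [(1S,2R,4aS,5R,8aS)-5-(2-bromoethyl)-2-hydroxy-1,4a-dimethyl-6-methylidenedecahydronaphthalen-1-yl]methyl (2E)-2-methylbut-2-enoate, via titanium(IV) alkoxide 7 (not isolated)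
Conditions: Cp2TiCl2 (2.5 equiv), Mn dust, THF, rt (green Cp2TiCl solution added slowly to 6, 0.01 M); then 1 M aq. HCl
Reagents that add atoms: none
Why: Cp2TiCl opens the epoxide by single-electron transfer at the more substituted carbon to give the tertiary C4 radical (O–Ti on C3), which closes ring A by 6-endo-trig addition to C5 of the C5=C10 alkene and then ring B by 6-endo-trig addition of the tertiary C10 radical to C9 of the C9=C8 alkene; the tertiary C8 radical has no further alkene in reach, is captured by a second Cp2TiCl and loses a hydrogen from the C8 methyl (β-hydride elimination or mixed disproportionation) to give C8=CH2, and acid work-up frees the C3 alcohol from 7. The closest known reaction type is the titanocene(III)-mediated radical cyclization of epoxypolyprenes, as in the conversion of 10,11-epoxyfarnesyl esters into 3-hydroxy-8(12)-drimenes. C3 keeps the configuration of the epoxide because its C–O bond is never broken, and it relays chirality by holding the bulky O–Ti group equatorial in the chair-like transition state of the first closure, in which the larger CH2O-tigloyl group of the planar C4 radical should take the pseudo-equatorial site (away from C2 and the C10 methyl), so that C4 ends with CH3 axial and CH2O trans to the C3 oxygen. The E geometry of the C5=C10 alkene in the chair–chair fold should give the trans ring fusion (H-5 anti to the C10 methyl), and the E geometry of the C9=C8 alkene should place the bromoethyl group on C9 equatorial. The step needs cyclization to outrun capture of the first radical by titanium (which would expel the β-acyloxy group) and needs the cascade to end at the bicycle with exocyclic hydrogen loss: slow addition keeps the stationary Ti(III) concentration low, the 6-endo closures onto trisubstituted alkenes are fast and give tertiary radicals, the chain ends at C12 in a bromide so no third ring can form, and loss of hydrogen from the unhindered methyl is the usual regiochemistry of this termination.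

**Step 6**
Reactants: 8 [(1S,2R,4aS,5R,8aS)-5-(2-bromoethyl)-2-hydroxy-1,4a-dimethyl-6-methylidenedecahydronaphthalen-1-yl]methyl (2E)-2-methylbut-2-enoate
Product: 9 [(1S,2R,4aS,5R,8aS)-2-acetoxy-5-(2-bromoethyl)-1,4a-dimethyl-6-methylidenedecahydronaphthalen-1-yl]methyl (2E)-2-methylbut-2-enoate
Conditions: Ac2O, Et3N, DMAP (cat.), CH2Cl2, 0 °C → rt
Reagents that add atoms: acetic anhydride, CC(=O)OC(C)=O
Why: DMAP-catalysed acetylation of the equatorial secondary C3 alcohol should be faster than 1,3-migration of the unreactive conjugated tigloyl group, and the primary bromide is inert.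

**Step 7**
Reactants: 10 but-2-yn-1-ol
Product: 11 tert-butyl(but-2-yn-1-yloxy)dimethylsilane
Conditions: TBSCl, imidazole, CH2Cl2, rt
Reagents that add atoms: tert-butyldimethylsilyl chloride, CC(C)(C)[Si](C)(C)Cl
Why: Standard silylation of a primary propargylic alcohol.

**Step 8**
Reactants: 11 tert-butyl(but-2-yn-1-yloxy)dimethylsilane
Product: 13 tert-butyl{[(2E)-3-iodobut-2-en-1-yl]oxy}dimethylsilane, via alkenylzirconocene chloride 12 (not isolated)
Conditions: Cp2Zr(H)Cl (2 equiv), THF, rt → 50 °C; then I2, 0 °C
Reagents that add atoms: iodine, II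
Why: Schwartz hydrozirconation adds H–Zr syn and, after equilibration in excess reagent, should place zirconium on the alkyne carbon that bears the small methyl group; iodinolysis with retention then gives the E iodide (I trans to CH2OTBS).

**Step 9**
Reactants: 9 [(1S,2R,4aS,5R,8aS)-2-acetoxy-5-(2-bromoethyl)-1,4a-dimethyl-6-methylidenedecahydronaphthalen-1-yl]methyl (2E)-2-methylbut-2-enoate; 13 tert-butyl{[(2E)-3-iodobut-2-en-1-yl]oxy}dimethylsilane
Product: 15 [(1S,2R,4aS,5R,8aS)-2-acetoxy-5-[(3E)-5-(tert-butyldimethylsilyloxy)-3-methylpent-3-en-1-yl]-1,4a-dimethyl-6-methylidenedecahydronaphthalen-1-yl]methyl (2E)-2-methylbut-2-enoate, via alkylzinc bromide 14 (not isolated)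
Conditions: Zn dust (activated), LiCl, THF, 50 °C; then 13, Pd(OAc)2 (cat.), SPhos (cat.), THF, rt → 40 °C
Reagents that add atoms: none
Why: Negishi alkyl–alkenyl coupling: zinc insertion into the primary bromide gives an alkylzinc halide that tolerates both esters and the exocyclic alkene, and palladium-catalysed coupling proceeds with retention of the iodide geometry, so the C12–C13 bond should form with the 13E alkene in place.

**Step 10**
Reactants: 15 [(1S,2R,4aS,5R,8aS)-2-acetoxy-5-[(3E)-5-(tert-butyldimethylsilyloxy)-3-methylpent-3-en-1-yl]-1,4a-dimethyl-6-methylidenedecahydronaphthalen-1-yl]methyl (2E)-2-methylbut-2-enoate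
Product: 16 [(1S,2R,4aS,5R,8aS)-2-acetoxy-5-[(3E)-5-hydroxy-3-methylpent-3-en-1-yl]-1,4a-dimethyl-6-methylidenedecahydronaphthalen-1-yl]methyl (2E)-2-methylbut-2-enoate (CNP0148037.1)
Conditions: HF·pyridine, pyridine, THF, 0 °C → rt
Reagents that add atoms: none
Why: Buffered, non-basic fluoride desilylation should cleave the primary allylic TBS ether while both esters stay in place, since no alkoxide forms that could trigger acyl migration.

**Compound list**

1 | (3E,7E)-4,8,12-trimethyltrideca-3,7,11-trien-1-ol ((E,E)-homofarnesol) | CC(C)=CCC/C(C)=C/CC/C(C)=C/CCO | starting material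
2 | (6E,10E)-13-bromo-2,6,10-trimethyltrideca-2,6,10-triene | CC(C)=CCC/C(C)=C/CC/C(C)=C/CCBr | intermediate
3 | (2E,6E,10E)-13-bromo-2,6,10-trimethyltrideca-2,6,10-trien-1-ol | OC/C(C)=C/CC/C(C)=C/CC/C(C)=C/CCBr | intermediate
4 | [(2R,3R)-3-[(3E,7E)-10-bromo-3,7-dimethyldeca-3,7-dien-1-yl]-2-methyloxiran-2-yl]methanol | OC[C@@]1(C)O[C@@H]1CC/C(C)=C/CC/C(C)=C/CCBr | intermediate
5 | tiglic acid, (2E)-2-methylbut-2-enoic acid | C/C=C(\C)C(=O)O | starting material
6 | [(2R,3R)-3-[(3E,7E)-10-bromo-3,7-dimethyldeca-3,7-dien-1-yl]-2-methyloxiran-2-yl]methyl (2E)-2-methylbut-2-enoate | C/C=C(\C)C(=O)OC[C@@]1(C)O[C@@H]1CC/C(C)=C/CC/C(C)=C/CCBr | intermediate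
7 | chlorobis(cyclopentadienyl)titanium(IV) alkoxide of 8 (Ti on the C3 oxygen) | C=C1CC[C@H]2[C@@](C)(CC[C@@H](O[Ti](Cl)(C3C=CC=C3)C3C=CC=C3)[C@]2(C)COC(=O)/C(C)=C/C)[C@@H]1CCBr | intermediate (not isolated)
8 | [(1S,2R,4aS,5R,8aS)-5-(2-bromoethyl)-2-hydroxy-1,4a-dimethyl-6-methylidenedecahydronaphthalen-1-yl]methyl (2E)-2-methylbut-2-enoate | C=C1CC[C@H]2[C@@](C)(CC[C@@H](O)[C@]2(C)COC(=O)/C(C)=C/C)[C@@H]1CCBr | intermediate
9 | [(1S,2R,4aS,5R,8aS)-2-acetoxy-5-(2-bromoethyl)-1,4a-dimethyl-6-methylidenedecahydronaphthalen-1-yl]methyl (2E)-2-methylbut-2-enoate | C=C1CC[C@H]2[C@@](C)(CC[C@@H](OC(C)=O)[C@]2(C)COC(=O)/C(C)=C/C)[C@@H]1CCBr | intermediate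
10 | but-2-yn-1-ol | CC#CCO | starting material
11 | tert-butyl(but-2-yn-1-yloxy)dimethylsilane | CC#CCO[Si](C)(C)C(C)(C)C | intermediate
12 | chlorobis(cyclopentadienyl)[(2E)-4-(tert-butyldimethylsilyloxy)but-2-en-2-yl]zirconium | C/C(=C\CO[Si](C)(C)C(C)(C)C)[Zr](Cl)(C1C=CC=C1)C1C=CC=C1 | intermediate (not isolated)
13 | tert-butyl{[(2E)-3-iodobut-2-en-1-yl]oxy}dimethylsilane | C/C(I)=C\CO[Si](C)(C)C(C)(C)C | intermediate
14 | alkylzinc bromide of 9 (C–Br of the 2-bromoethyl group replaced by C–ZnBr) | C=C1CC[C@H]2[C@@](C)(CC[C@@H](OC(C)=O)[C@]2(C)COC(=O)/C(C)=C/C)[C@@H]1CC[Zn]Br | intermediate (not isolated)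
15 | [(1S,2R,4aS,5R,8aS)-2-acetoxy-5-[(3E)-5-(tert-butyldimethylsilyloxy)-3-methylpent-3-en-1-yl]-1,4a-dimethyl-6-methylidenedecahydronaphthalen-1-yl]methyl (2E)-2-methylbut-2-enoate | C=C1CC[C@H]2[C@@](C)(CC[C@@H](OC(C)=O)[C@]2(C)COC(=O)/C(C)=C/C)[C@@H]1CC/C(C)=C/CO[Si](C)(C)C(C)(C)C | intermediate
16 | [(1S,2R,4aS,5R,8aS)-2-acetoxy-5-[(3E)-5-hydroxy-3-methylpent-3-en-1-yl]-1,4a-dimethyl-6-methylidenedecahydronaphthalen-1-yl]methyl (2E)-2-methylbut-2-enoate | C=C1CC[C@H]2[C@@](C)(CC[C@@H](OC(C)=O)[C@]2(C)COC(=O)/C(C)=C/C)[C@@H]1CC/C(C)=C/CO | target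

**Totals and risks**

Total step count: 10. Longest linear sequence: 8 (steps 1–6, 9, 10).

Most likely to fail:

1. Step 5. The first radical may be captured by titanium before it cyclizes, with reductive β-elimination of the tiglate. Rotamer control at C4 in the first ring closure may also be incomplete, since C4 is a planar radical and is not fixed by the epoxide. Fallback: the C4 CH2O is carried through the cascade as a bulky silyl ether (a poor leaving group with a stronger equatorial preference) and the tiglate is attached afterwards. It sets out from 4: TBSCl and imidazole in CH2Cl2 should give the epoxy silyl ether F1; the titanocene(III) conditions of step 5 should give the bicyclic hydroxy silyl ether F2; Ac2O, Et3N and DMAP the acetoxy silyl ether F3; HF·pyridine the acetoxy primary alcohol F4; esterification with 5 (DCC, DMAP) returns to the route at 9.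

2. Step 2. Site selectivity between the terminal and the two internal trisubstituted alkenes may be poor, and over-oxidation to the enal may limit conversion. Fallback: terminal degradation and E-selective rebuilding, setting out from 2. NBS in aqueous THF at 0 °C (selective for the terminal alkene) should give the bromohydrin F5; K2CO3 in MeOH the terminal epoxide F6; HIO4 in aqueous THF the trisnor aldehyde F7; Wittig reaction with Ph3P=C(CH3)CO2Et in CH2Cl2 the E enoate F8; DIBAL-H in CH2Cl2 at −78 °C returns to the route at 3.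

3. Step 9. Zinc insertion may be slow or incomplete on the late-stage bromide, and protodemetalation or β-hydride elimination at palladium may erode the coupling. Fallback: nickel-catalysed reductive cross-electrophile coupling of 9 with 13 (NiI2·glyme, 4,4'-di-tert-butyl-2,2'-bipyridine, Mn, DMA, rt), which needs no preformed organometallic and returns to the route at 15.

**Further compounds**

F1 | step 5 | tert-butyl{[(2R,3R)-3-[(3E,7E)-10-bromo-3,7-dimethyldeca-3,7-dien-1-yl]-2-methyloxiran-2-yl]methoxy}dimethylsilane | CC(C)(C)[Si](C)(C)OC[C@@]1(C)O[C@@H]1CC/C(C)=C/CC/C(C)=C/CCBr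
F2 | step 5 | (1S,2R,4aS,5R,8aS)-5-(2-bromoethyl)-1-{[(tert-butyldimethylsilyl)oxy]methyl}-1,4a-dimethyl-6-methylidenedecahydronaphthalen-2-ol | C=C1CC[C@H]2[C@@](C)(CC[C@@H](O)[C@]2(C)CO[Si](C)(C)C(C)(C)C)[C@@H]1CCBr
F3 | step 5 | (1S,2R,4aS,5R,8aS)-5-(2-bromoethyl)-1-{[(tert-butyldimethylsilyl)oxy]methyl}-1,4a-dimethyl-6-methylidenedecahydronaphthalen-2-yl acetate | C=C1CC[C@H]2[C@@](C)(CC[C@@H](OC(C)=O)[C@]2(C)CO[Si](C)(C)C(C)(C)C)[C@@H]1CCBr
F4 | step 5 | (1S,2R,4aS,5R,8aS)-5-(2-bromoethyl)-1-(hydroxymethyl)-1,4a-dimethyl-6-methylidenedecahydronaphthalen-2-yl acetate | C=C1CC[C@H]2[C@@](C)(CC[C@@H](OC(C)=O)[C@]2(C)CO)[C@@H]1CCBr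
F5 | step 2 | (6E,10E)-3,13-dibromo-2,6,10-trimethyltrideca-6,10-dien-2-ol (racemic at C3) | CC(C)(O)C(Br)CC/C(C)=C/CC/C(C)=C/CCBr
F6 | step 2 | 3-[(3E,7E)-10-bromo-3,7-dimethyldeca-3,7-dien-1-yl]-2,2-dimethyloxirane (racemic) | CC1(C)OC1CC/C(C)=C/CC/C(C)=C/CCBr
F7 | step 2 | (4E,8E)-11-bromo-4,8-dimethylundeca-4,8-dienal | O=CCC/C(C)=C/CC/C(C)=C/CCBr
F8 | step 2 | ethyl (2E,6E,10E)-13-bromo-2,6,10-trimethyltrideca-2,6,10-trienoate | CCOC(=O)/C(C)=C/CC/C(C)=C/CC/C(C)=C/CCBr
F0 | step 9 | none | none
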